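## Structural features

The target is a daucane. A cyclopentane ring A (C1 to C5) is fused through the C1–C5 bond to a seven-membered ring B (C1, C5, C6, C7, C8, C9, C10). It carries an isopropyl carbinol at C4, an angular methyl on the quaternary C1, a 4-hydroxybenzoate on O6 and a trisubstituted epoxide across C8–C9 with the methyl on C8.

Four of the six stereocentres are contiguous (C4–C5–C6 and C5–C1); C8 and C9 lie across ring B. Read from the SMILES, the angular methyl, the C4 hydroxyl and O6 share one face (β), and H5 and the epoxide oxygen share the other (α). The fusion is therefore trans and O6 is syn-1,3 to the angular methyl.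

The fragile groups are the trisubstituted epoxide (acid-labile, and within reach of the C4 hydroxyl at C9), the phenolic aryl ester (base and nucleophiles) and the tertiary alcohol (dehydration). Any intermediate with a C4 carbonyl is also delicate, because C5 is then epimerisable and O6 is a β-leaving group.

The real difficulty is the quaternary C1 next to the ring-fusion methine C5. The trans fusion is probably not the more stable one while C4 is a carbonyl, and O6 is crowded.

In ring A, C4 has C3 and C5 as neighbours and C1 lies two bonds away. That is the pattern of a cyclopent-2-enone (C4=O, C2=C3) whose C1–C2 bond can be made by 4π electrocyclisation of a divinyl ketone in which the C5=C1 alkene belongs to ring B. A silyl group on C2 fixes the alkene at C2=C3.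

## Logic of the disconnections

**27 ⇒ 26 ⇒ 25.** The phenol O–H is taken back to an O–Si bond, and the two C–O bonds of the epoxide (C8–O, C9–O) are removed to give the C8=C9 alkene. The epoxide is the most acid-sensitive group and should arrive late; the phenol must be masked during acylation. 25 has four stereocentres and only robust functions. The forward oxidation must attack the α face of the only alkene, and the last unmasking must spare epoxide and ester.

**25 ⇒ 20 + 23 (23 ⇒ 21).** The O6–C(=O) ester bond is cut, so that the aryl unit is attached after all carbanion chemistry. This leaves the diol 20 and an acid made in one step. The forward step must acylate a hindered secondary hydroxyl beside a tertiary one.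

**20 ⇒ 19 ⇒ 18.** The O6–Si bond is restored and the C4–isopropyl bond is cut. The tertiary carbinol is the adduct of an isopropyl nucleophile to a C4 ketone, and that ketone is what a cyclopentenone-forming ring closure delivers. One stereocentre and one branch are removed. The addition must come from the α face of an enolisable ketone without disturbing C5 or O6.

**18 ⇒ 17.** Two C–H bonds (C2, C3) are removed to give the enone, the direct product of the ring closure. The forward 1,4-reduction must leave C8=C9 and C5 alone.

**17 ⇒ 15 (through 16).** The C1–C2 bond is cut. This removes ring A, the quaternary C1 and the C5 stereocentre together; 15 is monocyclic with one stereocentre (C6). The forward step needs one sense of conrotation, protonation of 16 at C5 from the α face, and survival of the silyl ether under a Lewis acid.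

**15 ⇒ 14 ⇒ 9 + 12 (12 ⇒ 11 ⇒ 10).** After C4 is adjusted to the carbinol, the C4–C5 bond is cut. This pairs a C5 alkenylmetal from ring B with a three-carbon silylated enal. The forward step needs halogen–metal exchange on a tetrasubstituted alkenyl bromide beside a silyloxy group, and an E-vinylsilane.

**9 ⇒ 8 ⇒ 7 ⇒ 6.** The O–Si bond is removed, and the C6 carbinol is traced through the ketone to the racemic alcohol. The single stereocentre of the precursor then comes from a catalyst-controlled reduction. The demand is high enantioselectivity on a seven-membered bromodienone and no migration of the skipped alkene.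

**6 ⇒ 5 ⇒ 2 + 3 (2 ⇒ 1).** The C1–C5 and C5–C6 bonds are cut (one-carbon insertion), then the cyclopropane, then the dihydroarene. Ring B with both methyls, C8=C9, O6 and a C5 halogen comes from an aromatic commodity. The forward steps need mono-cyclopropanation and capture of the allyl cation at its CH terminus.

## Other disconnections considered

**Alternative 1:** The cut lies inside ring B, at C1–C5 and C5–C6, so that C5 is a one-carbon unit inserted into a six-membered ring. Forward, dibromocarbene adds to one alkene of 2 and the adduct 5 is opened with AgClO4 in aqueous acetone to the racemic bromodienol A1 (identical with 6).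
- In its favour: an aromatic feedstock delivers ring B with both methyls, the C8=C9 alkene, O6 and a C5 halogen handle in three operations, by well-understood carbene addition and two-electron disrotatory ring opening.
- Against it as the strategic centre: it makes no bond of ring A, no quaternary centre and no defined stereocentre. A1 is racemic and must be oxidised and reduced again, and the capture of the bromoallyl cation by water has a regiochemical question of its own.
- Comparison: on robustness, cost and precedent it is the better step. On structural gain it is weaker, since C1, C5 and the fusion stay open. On step economy it is equal, because it is not a rival but a subroutine: the chosen plan uses it as steps 2 and 3 and still needs the electrocyclisation.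

**Alternative 2:** Two bonds are cut at once, C1–C5 and C6–C7, which opens both rings and leads to the enyne A2. In A2 the alkyne C5≡C6 is tethered through C4–C3–C2 to a trisubstituted siloxyvinylcyclopropane. Forward, [Rh(CO)2Cl]2 would join the two π components with cleavage of the C9–C7 cyclopropane bond, a (5+2) cycloaddition through a rhodacycle, to give the bicyclic dienol ether A3.
- In its favour: rings A and B and the quaternary C1 form in one catalytic, atom-economical step, with the C4 carbinol and the isopropyl group already in place. In convergence and in bonds formed per step it is better than the chosen plan.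
- Against it here: the oxygen of A3 sits at C9, where the target needs an alkene, and C6 arrives as an alkene carbon, where the target needs oxygen. Turning the C9 enol ether into C8=C9 (ketone, enol triflate, reduction) costs a redox sequence. A syn hydroboration of C5=C6 would put H5 and O6 on the same face, whereas the target has them on opposite faces, so C6 would also have to be inverted. The alkene carbon C1 of A2 is fully substituted, which should slow metallacycle formation. The relay from C4 to C1 is not assured, and single-enantiomer A2 (a tertiary propargylic ether) is a multi-step problem.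
- Comparison: both key steps are metal-promoted ring closures, pericyclic in the chosen plan and organometallic here. A3 is closer to the carbon skeleton but further from the oxygenation pattern. The stronger key step is expected to be paid for by a longer endgame, so the totals should be similar or worse.

**Alternative 3:** One bond of ring B is cut, C7–C8, leading to the cyclopentane A4. In A4, C5 carries a silyl enol ether (C6=C7) and C1 carries a side chain ending in a vinylsilane whose C8 bears silicon and the methyl. Forward, constant-current oxidation at a carbon anode (LiClO4, MeOH–THF, 2,6-lutidine) would give the enol ether radical cation, which is trapped at C7 by C8. Loss of the second electron and of the silyl group would leave the C8=C9 alkene and the C6 ketone A5.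
- In its favour: the C8=C9 alkene and an oxygen at C6 appear where they are needed, and no stoichiometric oxidant is used. The C1/C5 relationship is set on a cyclopentane before ring B exists, so the trans fusion does not rest on a kinetic protonation; on that point it is better than the chosen plan.
- Against it here: seven-membered closure by radical-cation/alkene coupling is slower than the five- and six-membered cases and competes with solvent trapping. C5 of A5 lies between a ketone and a β-silyloxy carbinol (epimerisation, elimination, retro-aldol), and the ketone must still be reduced to the more hindered alcohol. Above all A4, with two fully substituted centres and three contiguous stereocentres, needs a long enantioselective synthesis.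
- Comparison: C6 comes from hydride delivery to a ketone in both plans (catalyst-controlled in the chosen one, substrate-controlled here), so they are equal there. The anodic step is a one-electron umpolung and the chosen step a pericyclic closure, with silicon fixing the alkene in both. The chosen plan should be shorter, because its chiral information is one catalyst-made carbinol.

Key step: step 11

**Assumption:** the SMILES is read literally, which gives (1R,4R,5S,6R,8R,9S) in daucane numbering, with O6 on the same face as the angular methyl and the C4 hydroxyl.

**Convention:** C-numbers are the daucane numbers of the target throughout, also for intermediates.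

**Remark on the control element:** C6 is bonded to C5, the carbon α to the carbonyl, and not to the bond-forming terminus C1. Its influence on C1 is therefore relayed through the conformation of ring B, and the route is written with that in mind.

## Route

Step 1
Reactants: 1 p-xylene
Product: 2 1,4-dimethylcyclohexa-1,4-diene
Conditions: Li, NH3(l), EtOH, Et2O, −78 → −33 °C
Reagents that add atoms: none
Why: Birch reduction; the two alkyl groups end up on the remaining double bonds, so the non-conjugated diene with two equivalent trisubstituted alkenes is expected.

Step 2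
Reactants: 2 1,4-dimethylcyclohexa-1,4-diene; 3 bromoform
Product: 5 racemic 7,7-dibromo-1,4-dimethylbicyclo[4.1.0]hept-3-ene, via dibromocarbene 4 (not isolated)
Conditions: KOt-Bu, pentane, −20 → 0 °C (2 in 1.5-fold excess)
Reagents that add atoms: none
Why: α-Elimination from 3 gives the carbene, which adds stereospecifically in a (2+1) cheletropic cycloaddition to one of the two equivalent alkenes; the excess of 2 limits double addition, and the cis fusion is the only one possible.

Step 3
Reactants: 5 racemic 7,7-dibromo-1,4-dimethylbicyclo[4.1.0]hept-3-ene
Product: 6 racemic 2-bromo-3,6-dimethylcyclohepta-2,5-dien-1-ol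
Conditions: AgClO4, acetone–H2O, 0 °C → rt
Reagents that add atoms: water, O
Why: Silver-assisted loss of the endo bromide with concerted disrotatory opening of the cyclopropane (two-electron electrocyclic ring opening) gives a cis bromoallyl cation inside the seven-membered ring; water should end up at the CH terminus, which keeps the tetrasubstituted bromoalkene, because a tertiary allylic alcohol would re-ionise in the acid that forms.

Step 4
Reactants: 6 racemic 2-bromo-3,6-dimethylcyclohepta-2,5-dien-1-ol
Product: 7 2-bromo-3,6-dimethylcyclohepta-2,5-dien-1-one
Conditions: 1,1,1-triacetoxy-1,2-benziodoxol-3(1H)-one (DMP), pyridine, CH2Cl2, 0 °C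
Reagents that add atoms: none
Why: Hypervalent-iodine oxidation of the secondary allylic alcohol; the buffered medium is chosen so that the C8=C9 alkene, now β,γ to the carbonyl, does not move into conjugation.

Step 5
Reactants: 7 2-bromo-3,6-dimethylcyclohepta-2,5-dien-1-one
Product: 8 (1R)-2-bromo-3,6-dimethylcyclohepta-2,5-dien-1-ol
Conditions: (S)-2-methyl-CBS-oxazaborolidine (C18H20BNO, 15 mol %), catecholborane, toluene, −78 °C
Reagents that add atoms: none
Why: CBS reduction of an α-bromoenone, a known substrate class in which the bromoalkene arm acts as the large group; with the (S)-catalyst the hydride should be delivered to give the (R)-carbinol, which is C6 of the target, and catecholborane leaves the isolated alkene alone.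

Step 6
Reactants: 8 (1R)-2-bromo-3,6-dimethylcyclohepta-2,5-dien-1-ol
Product: 9 {[(1R)-2-bromo-3,6-dimethylcyclohepta-2,5-dien-1-yl]oxy}(tert-butyl)dimethylsilane
Conditions: TBSCl, imidazole, DMF, rt
Reagents that add atoms: tert-butyldimethylsilyl chloride, CC(C)(C)[Si](C)(C)Cl
Why: Standard silylation; the group masks the hydroxyl toward t-BuLi, serves as the conformational and steric control element of the key step, and is removable with fluoride.

Step 7
Reactants: 10 3-(trimethylsilyl)prop-2-yn-1-ol
Product: 11 (2E)-3-(trimethylsilyl)prop-2-en-1-ol
Conditions: NaAlH2(OCH2CH2OMe)2, Et2O, 0 °C → rt; then H2O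
Reagents that add atoms: none
Why: Alkoxide-directed trans-hydroalumination of the propargylic alcohol followed by protonolysis should give the E-vinylsilane.

Step 8
Reactants: 11 (2E)-3-(trimethylsilyl)prop-2-en-1-ol
Product: 12 (2E)-3-(trimethylsilyl)prop-2-enal
Conditions: MnO2, CH2Cl2, rt
Reagents that add atoms: none
Why: Selective oxidation of an allylic alcohol on MnO2; the E geometry and the C–Si bond are not touched.

Step 9
Reactants: 9 {[(1R)-2-bromo-3,6-dimethylcyclohepta-2,5-dien-1-yl]oxy}(tert-butyl)dimethylsilane; 12 (2E)-3-(trimethylsilyl)prop-2-enal
Product: 14 (2E)-1-[(7R)-7-{[tert-butyl(dimethyl)silyl]oxy}-2,5-dimethylcyclohepta-1,4-dien-1-yl]-3-(trimethylsilyl)prop-2-en-1-ol (both carbinol epimers), via alkenyllithium 13 (not isolated)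
Conditions: t-BuLi (2.1 equiv), Et2O, −78 °C; then 12, −78 °C; then H2O
Reagents that add atoms: none
Why: Bromine–lithium exchange (the second equivalent of t-BuLi consumes t-BuBr) gives an alkenyllithium that cannot β-eliminate the silyloxy group without forming a seven-membered cyclic allene; 1,2-addition to the enal forms the C4–C5 bond, and the new carbinol centre needs no control because it is oxidised next.

Step 10
Reactants: 14 (2E)-1-[(7R)-7-{[tert-butyl(dimethyl)silyl]oxy}-2,5-dimethylcyclohepta-1,4-dien-1-yl]-3-(trimethylsilyl)prop-2-en-1-ol
Product: 15 (2E)-1-[(7R)-7-{[tert-butyl(dimethyl)silyl]oxy}-2,5-dimethylcyclohepta-1,4-dien-1-yl]-3-(trimethylsilyl)prop-2-en-1-one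
Conditions: MnO2, CH2Cl2, rt
Reagents that add atoms: none
Why: Oxidation of a doubly allylic alcohol to the cross-conjugated dienone under neutral conditions that leave both silyl groups and the skipped diene intact.

Step 11
Reactants: 15 (2E)-1-[(7R)-7-{[tert-butyl(dimethyl)silyl]oxy}-2,5-dimethylcyclohepta-1,4-dien-1-yl]-3-(trimethylsilyl)prop-2-en-1-one
Product: 17 (3aS,8R,8aS)-8-{[tert-butyl(dimethyl)silyl]oxy}-3a,6-dimethyl-4,7,8,8a-tetrahydroazulen-1(3aH)-one, via dichloroiron dienolate 16 (not isolated)
Conditions: FeCl3 (1.1 equiv), CH2Cl2, −50 → −10 °C; then cold aq. NaHCO3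
Reagents that add atoms: none
Why: FeCl3 binds the carbonyl oxygen and turns the cross-conjugated dienone into a 3-oxidopentadienyl cation (C2=C3–C4–C5=C1), which closes ring A by a thermally allowed four-electron conrotatory electrocyclisation that forms the C1–C2 bond and leaves an oxyallyl cation across C3–C4–C5. The C2–Si bond stabilises the charge at C3 and chloride then removes the silyl group, so the alkene is fixed at C2=C3 and the dienolate 16 remains until water protonates C5 in the quench. The closest known reaction type is the silicon-directed Nazarov cyclisation of cycloalkenyl β-silylvinyl ketones; the present case differs only in the fully substituted ring terminus and the allylic silyloxy group. One five-membered ring closes, by pericyclic union of the termini C1 and C2, with ring B as the backbone that holds the cation in its U shape. C1: the only stereocentre, C6, is bonded to C5 and not to the terminus; allylic strain with the iron-complexed acyl group forces its C–O bond pseudo-axial on the β face, and the sense of conrotation that turns C10 toward the α face and bonds C2 to the α lobe of C1 avoids this group, so the methyl ends up β, syn to O6. C5: in 16 ring A is planar and C5 is flanked on the β face by that silyloxy group and by the angular methyl, so kinetic protonation from the α face, giving the trans fusion, is expected. The step therefore needs one sense of conrotation, α protonation and no ionisation or β-elimination at C6; these rest on the pseudo-axial bulky silyl ether, the low temperature and a cold buffered quench, and because the trans-fused enone is probably the less stable C5 epimer it is kept away from acid and base and reduced at once.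

Step 12
Reactants: 17 (3aS,8R,8aS)-8-{[tert-butyl(dimethyl)silyl]oxy}-3a,6-dimethyl-4,7,8,8a-tetrahydroazulen-1(3aH)-one
Product: 18 (3aR,8R,8aS)-8-{[tert-butyl(dimethyl)silyl]oxy}-3a,6-dimethyl-3,3a,4,7,8,8a-hexahydroazulen-1(2H)-one
Conditions: [(Ph3P)CuH]6 (0.4 equiv), C6H6, H2O, rt
Reagents that add atoms: none
Why: Conjugate hydride transfer from the phosphine-stabilised copper hydride to C2 and protonation of the copper enolate at C3; the reagent does not reduce the isolated trisubstituted alkene, and the neutral medium should leave C5 and the β-silyloxy group alone.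

Step 13
Reactants: 18 (3aR,8R,8aS)-8-{[tert-butyl(dimethyl)silyl]oxy}-3a,6-dimethyl-3,3a,4,7,8,8a-hexahydroazulen-1(2H)-one
Product: 19 (1R,3aR,8R,8aS)-8-{[tert-butyl(dimethyl)silyl]oxy}-3a,6-dimethyl-1-(propan-2-yl)-1,2,3,3a,4,7,8,8a-octahydroazulen-1-ol
Conditions: i-PrMgCl, CeCl3, THF, −78 °C; then H2O
Reagents that add atoms: isopropylmagnesium chloride, CC(C)[Mg]Cl
Why: 1,2-Addition of the weakly basic organocerium reagent, which suppresses enolisation and β-hydride reduction; attack is expected on the α face of the C4 carbonyl, away from the angular methyl and the silyloxy-bearing C6 branch, which sets C4 with the hydroxyl β and the isopropyl group α.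

Step 14
Reactants: 19 (1R,3aR,8R,8aS)-8-{[tert-butyl(dimethyl)silyl]oxy}-3a,6-dimethyl-1-(propan-2-yl)-1,2,3,3a,4,7,8,8a-octahydroazulen-1-ol
Product: 20 (1R,3aR,8R,8aS)-3a,6-dimethyl-1-(propan-2-yl)-1,2,3,3a,4,7,8,8a-octahydroazulene-1,8-diol
Conditions: Bu4NF, THF, 50 °C
Reagents that add atoms: none
Why: Fluoride cleavage of the secondary silyl ether; no other group in the molecule reacts with fluoride.

Step 15
Reactants: 21 4-hydroxybenzoic acid
Product: 23 4-{[tert-butyl(dimethyl)silyl]oxy}benzoic acid, via bis-silylated silyl ester 22 (not isolated)
Conditions: TBSCl (2.2 equiv), imidazole, DMF, rt; then AcOH–THF–H2O, rt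
Reagents that add atoms: tert-butyldimethylsilyl chloride, CC(C)(C)[Si](C)(C)Cl
Why: Both acidic hydroxyls are silylated, and the far more labile silyl ester is then hydrolysed selectively, leaving the aryl silyl ether.

Step 16
Reactants: 20 (1R,3aR,8R,8aS)-3a,6-dimethyl-1-(propan-2-yl)-1,2,3,3a,4,7,8,8a-octahydroazulene-1,8-diol; 23 4-{[tert-butyl(dimethyl)silyl]oxy}benzoic acid
Product: 25 (3R,3aS,4R,8aR)-3-hydroxy-6,8a-dimethyl-3-(propan-2-yl)-1,2,3,3a,4,5,8,8a-octahydroazulen-4-yl 4-{[tert-butyl(dimethyl)silyl]oxy}benzoate, via mixed anhydride 24 (not isolated)
Conditions: 23, 2,4,6-Cl3C6H2COCl, Et3N, THF, rt; then 20, 4-(dimethylamino)pyridine, toluene, 60 °C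
Reagents that add atoms: none
Why: Yamaguchi esterification; the pyridine catalyst transfers the less hindered aroyl group of the mixed anhydride to the secondary O6 hydroxyl, the tertiary C4 hydroxyl is too hindered to compete, and no stereocentre is touched.

Step 17
Reactants: 25 (3R,3aS,4R,8aR)-3-hydroxy-6,8a-dimethyl-3-(propan-2-yl)-1,2,3,3a,4,5,8,8a-octahydroazulen-4-yl 4-{[tert-butyl(dimethyl)silyl]oxy}benzoate
Product: 26 (1R,4R,5S,6R,8R,9S)-8,9-epoxy-4-hydroxydaucan-6-yl 4-{[tert-butyl(dimethyl)silyl]oxy}benzoate (daucane numbering; epoxide oxygen α)
Conditions: mCPBA, NaHCO3, CH2Cl2, 0 °C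
Reagents that add atoms: 3-chloroperoxybenzoic acid, O=C(OO)c1cccc(Cl)c1
Why: Prilezhaev epoxidation of the only alkene; the concerted syn transfer of oxygen is expected on the α face, anti to the angular methyl and to the O6 ester (no free hydroxyl is close enough to steer the peracid), which sets C8 and C9, and the bicarbonate buffer protects the new epoxide from acid-induced opening by the C4 hydroxyl.

Step 18
Reactants: 26 (1R,4R,5S,6R,8R,9S)-8,9-epoxy-4-hydroxydaucan-6-yl 4-{[tert-butyl(dimethyl)silyl]oxy}benzoate
Product: 27 (1R,4R,5S,6R,8R,9S)-8,9-epoxy-4-hydroxydaucan-6-yl 4-hydroxybenzoate (the target)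
Conditions: Bu4NF, AcOH, THF, 0 °C
Reagents that add atoms: none
Why: Aryl silyl ethers are cleaved by fluoride within minutes at this temperature; the acetic acid buffer keeps the phenoxide from attacking the ester or the epoxide.

## Compound list

1 | p-xylene | Cc1ccc(C)cc1 | starting material
2 | 1,4-dimethylcyclohexa-1,4-diene | CC1=CCC(C)=CC1 | intermediate
3 | bromoform | BrC(Br)Br | starting material
4 | dibromocarbene | Br[C]Br | intermediate (not isolated)
5 | racemic 7,7-dibromo-1,4-dimethylbicyclo[4.1.0]hept-3-ene (cis-fused) | CC1=CCC2(C)C(C1)C2(Br)Br | intermediate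
6 | racemic 2-bromo-3,6-dimethylcyclohepta-2,5-dien-1-ol | CC1=C(Br)C(O)CC(C)=CC1 | intermediate
7 | 2-bromo-3,6-dimethylcyclohepta-2,5-dien-1-one | CC1=C(Br)C(=O)CC(C)=CC1 | intermediate
8 | (1R)-2-bromo-3,6-dimethylcyclohepta-2,5-dien-1-ol | BrC1=C(C)CC=C(C)C[C@H]1O | intermediate
9 | {[(1R)-2-bromo-3,6-dimethylcyclohepta-2,5-dien-1-yl]oxy}(tert-butyl)dimethylsilane | BrC1=C(C)CC=C(C)C[C@H]1O[Si](C)(C)C(C)(C)C | intermediate
10 | 3-(trimethylsilyl)prop-2-yn-1-ol | C[Si](C)(C)C#CCO | starting material
11 | (2E)-3-(trimethylsilyl)prop-2-en-1-ol | C[Si](C)(C)/C=C/CO | intermediate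
12 | (2E)-3-(trimethylsilyl)prop-2-enal | C[Si](C)(C)/C=C/C=O | intermediate
13 | [(7R)-7-{[tert-butyl(dimethyl)silyl]oxy}-2,5-dimethylcyclohepta-1,4-dien-1-yl]lithium | [Li]C1=C(C)CC=C(C)C[C@H]1O[Si](C)(C)C(C)(C)C | intermediate (not isolated)
14 | (2E)-1-[(7R)-7-{[tert-butyl(dimethyl)silyl]oxy}-2,5-dimethylcyclohepta-1,4-dien-1-yl]-3-(trimethylsilyl)prop-2-en-1-ol, both carbinol epimers | C[Si](C)(C)/C=C/C(O)C1=C(C)CC=C(C)C[C@H]1O[Si](C)(C)C(C)(C)C | intermediate
15 | (2E)-1-[(7R)-7-{[tert-butyl(dimethyl)silyl]oxy}-2,5-dimethylcyclohepta-1,4-dien-1-yl]-3-(trimethylsilyl)prop-2-en-1-one | C[Si](C)(C)/C=C/C(=O)C1=C(C)CC=C(C)C[C@H]1O[Si](C)(C)C(C)(C)C | intermediate (precursor of the key step)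
16 | dichloroiron dienolate of 17 (O4–FeCl2; C4=C5 and C2=C3) | Cl[Fe](Cl)OC1=C2[C@H](O[Si](C)(C)C(C)(C)C)CC(C)=CC[C@@]2(C)C=C1 | intermediate (not isolated)
17 | (3aS,8R,8aS)-8-{[tert-butyl(dimethyl)silyl]oxy}-3a,6-dimethyl-4,7,8,8a-tetrahydroazulen-1(3aH)-one | O=C1C=C[C@]2(C)CC=C(C)C[C@@H](O[Si](C)(C)C(C)(C)C)[C@H]21 | intermediate (product of the key step)
18 | (3aR,8R,8aS)-8-{[tert-butyl(dimethyl)silyl]oxy}-3a,6-dimethyl-3,3a,4,7,8,8a-hexahydroazulen-1(2H)-one | O=C1CC[C@]2(C)CC=C(C)C[C@@H](O[Si](C)(C)C(C)(C)C)[C@H]21 | intermediate
19 | (1R,3aR,8R,8aS)-8-{[tert-butyl(dimethyl)silyl]oxy}-3a,6-dimethyl-1-(propan-2-yl)-1,2,3,3a,4,7,8,8a-octahydroazulen-1-ol | CC(C)[C@]1(O)CC[C@]2(C)CC=C(C)C[C@@H](O[Si](C)(C)C(C)(C)C)[C@H]21 | intermediate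
20 | (1R,3aR,8R,8aS)-3a,6-dimethyl-1-(propan-2-yl)-1,2,3,3a,4,7,8,8a-octahydroazulene-1,8-diol | CC(C)[C@]1(O)CC[C@]2(C)CC=C(C)C[C@@H](O)[C@H]21 | intermediate
21 | 4-hydroxybenzoic acid | O=C(O)c1ccc(O)cc1 | starting material
22 | tert-butyldimethylsilyl 4-{[tert-butyl(dimethyl)silyl]oxy}benzoate | CC(C)(C)[Si](C)(C)Oc1ccc(cc1)C(=O)O[Si](C)(C)C(C)(C)C | intermediate (not isolated)
23 | 4-{[tert-butyl(dimethyl)silyl]oxy}benzoic acid | CC(C)(C)[Si](C)(C)Oc1ccc(cc1)C(O)=O | intermediate
24 | 4-{[tert-butyl(dimethyl)silyl]oxy}benzoic 2,4,6-trichlorobenzoic anhydride | CC(C)(C)[Si](C)(C)Oc1ccc(cc1)C(=O)OC(=O)c1c(Cl)cc(Cl)cc1Cl | intermediate (not isolated)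
25 | (3R,3aS,4R,8aR)-3-hydroxy-6,8a-dimethyl-3-(propan-2-yl)-1,2,3,3a,4,5,8,8a-octahydroazulen-4-yl 4-{[tert-butyl(dimethyl)silyl]oxy}benzoate | CC(C)[C@]1(O)CC[C@]2(C)CC=C(C)C[C@@H](OC(=O)c3ccc(O[Si](C)(C)C(C)(C)C)cc3)[C@H]21 | intermediate
26 | (1R,4R,5S,6R,8R,9S)-8,9-epoxy-4-hydroxydaucan-6-yl 4-{[tert-butyl(dimethyl)silyl]oxy}benzoate | CC(C)[C@]1(O)CC[C@]2(C)C[C@@H]3O[C@]3(C)C[C@@H](OC(=O)c3ccc(O[Si](C)(C)C(C)(C)C)cc3)[C@H]21 | intermediate
27 | (1R,4R,5S,6R,8R,9S)-8,9-epoxy-4-hydroxydaucan-6-yl 4-hydroxybenzoate | CC(C)[C@]1(O)CC[C@]2(C)C[C@@H]3O[C@]3(C)C[C@@H](OC(=O)c3ccc(O)cc3)[C@H]21 | target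

## Step count and least certain steps

Total step count: 18. Longest linear sequence: 15 steps (1 to 27 through steps 1–6, 9–14 and 16–18).

**Step 11 (key step).** The most likely failure is protonation of dienolate 16 from the β face, or acid-mediated equilibration at C5 after the quench, so that the cis-fused epimer builds up. The trans-fused cyclopentenone is probably the less stable C5 epimer, and the two faces of C5 differ only by the C6 silyloxy group and by a methyl against a ring methylene. The sense of conrotation is a second uncertainty, since C6 acts on C1 only through the ring conformation.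

Fallback: ring closure and the setting of C5 are taken apart. The route sets out from 15 as before. The crude product, including the cis-fused (3aS,8R,8aR) enone F1, is deprotonated at C5 (the only enolisable position, C1 being fully substituted) with LiN(SiMe3)2 in THF at −78 °C to the cross-conjugated lithium dienolate F2. F2 is then protonated at −78 °C by the hindered 2,6-di-tert-butyl-4-methylphenol, which should reach C5 only from the α face. This returns to 17 and recycles the wrong epimer.

**Step 3.** The most likely failure is capture of the bromoallyl cation by water at the methyl-bearing terminus, or acid-induced migration of the skipped diene, because the tertiary terminus carries more of the charge and strong acid is set free.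

Fallback: the regiochemistry is made irrelevant by an oxidative transposition. From 5 the opening is run with CaCO3 as buffer. The crude mixture of 6 and the tertiary alcohol racemic 2-bromo-1,5-dimethylcyclohepta-2,5-dien-1-ol F3 is oxidised with C5H5NH[CrO3Cl] (pyridinium chlorochromate) in CH2Cl2. 6 is oxidised directly and F3 by 1,3-transposition of its chromate ester (Babler–Dauben oxidation), so both converge on 7.

**Step 5.** The most likely failure is incomplete enantioselection. The flexible seven-membered ring and the alkene on the CH2 side make the two flanks of the ketone less different than in the six-membered bromoenones for which the reduction is established.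

Fallback: resolution in place of asymmetric reduction. From racemic 6 (step 4 is then not needed), lipase from Burkholderia cepacia and vinyl acetate in t-BuOMe are expected, by the usual empirical size rule, to acetylate the (R)-enantiomer to (1R)-2-bromo-3,6-dimethylcyclohepta-2,5-dien-1-yl acetate F4 and to leave (1S)-2-bromo-3,6-dimethylcyclohepta-2,5-dien-1-ol F5. After separation, K2CO3 in MeOH converts F4 into 8. F5 can be fed back through 7.

**Step 13.** The most likely failure is enolisation of the ketone or β-hydride transfer from the branched reagent in place of addition, together with incomplete α-face selectivity. The carbonyl is flanked by a tertiary centre and the nucleophile is secondary.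

Fallback: a smaller sp2 nucleophile followed by hydrogenation. From 18, CH2=C(CH3)MgBr with CeCl3 in THF at −78 °C should give the isopropenyl carbinol F6. H2 with RhCl(PPh3)3 in benzene then saturates the 1,1-disubstituted alkene in preference to the trisubstituted ring alkene, which returns to 19.

**Step 16.** The most likely failure is slow or incomplete acylation of O6. This hydroxyl is syn-1,3 to the angular methyl and sits next to C5, which has two fully substituted neighbours.

Fallback: acylation before the isopropyl group is introduced. From 18, HF·pyridine in THF gives the hydroxy ketone F7. Esterification with 23 through 24 as in step 16 gives the keto ester F8, in which C4 is still trigonal and O6 less crowded. i-PrMgCl with CeCl3 at −78 °C should then add to the ketone much faster than to the aryl ester, which returns to 25.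

**Step 17.** The most likely failure is insufficient facial selectivity of the oxygen transfer, because the alkene is two bonds away from both β substituents that are meant to shield it.

Fallback: a two-step halohydrin route that inverts the facial outcome. From 25, N-bromosuccinimide in THF–H2O gives the bromohydrin F9 (bromonium ion on the face the peracid prefers, water at C8 from the other face). DBU then closes the epoxide by displacement of bromide at C9, which places the oxygen on the face opposite to the one chosen by the electrophile and returns to 26.

## Further compounds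

F1 | step 11 | (3aS,8R,8aR)-8-{[tert-butyl(dimethyl)silyl]oxy}-3a,6-dimethyl-4,7,8,8a-tetrahydroazulen-1(3aH)-one (cis-fused C5 epimer of 17) | O=C1C=C[C@]2(C)CC=C(C)C[C@@H](O[Si](C)(C)C(C)(C)C)[C@@H]21
F2 | step 11 | lithium dienolate of 17 (O4–Li; C4=C5 and C2=C3) | [Li]OC1=C2[C@H](O[Si](C)(C)C(C)(C)C)CC(C)=CC[C@@]2(C)C=C1
F3 | step 3 | racemic 2-bromo-1,5-dimethylcyclohepta-2,5-dien-1-ol | CC1(O)CC=C(C)CC=C1Br
F4 | step 5 | (1R)-2-bromo-3,6-dimethylcyclohepta-2,5-dien-1-yl acetate | BrC1=C(C)CC=C(C)C[C@H]1OC(C)=O
F5 | step 5 | (1S)-2-bromo-3,6-dimethylcyclohepta-2,5-dien-1-ol | BrC1=C(C)CC=C(C)C[C@@H]1O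
F6 | step 13 | (1S,3aR,8R,8aS)-8-{[tert-butyl(dimethyl)silyl]oxy}-3a,6-dimethyl-1-(prop-1-en-2-yl)-1,2,3,3a,4,7,8,8a-octahydroazulen-1-ol | CC(=C)[C@]1(O)CC[C@]2(C)CC=C(C)C[C@@H](O[Si](C)(C)C(C)(C)C)[C@H]21
F7 | step 16 | (3aR,8R,8aS)-8-hydroxy-3a,6-dimethyl-3,3a,4,7,8,8a-hexahydroazulen-1(2H)-one | O=C1CC[C@]2(C)CC=C(C)C[C@@H](O)[C@H]21
F8 | step 16 | (3aS,4R,8aR)-6,8a-dimethyl-3-oxo-1,2,3,3a,4,5,8,8a-octahydroazulen-4-yl 4-{[tert-butyl(dimethyl)silyl]oxy}benzoate | O=C1CC[C@]2(C)CC=C(C)C[C@@H](OC(=O)c3ccc(O[Si](C)(C)C(C)(C)C)cc3)[C@H]21
F9 | step 17 | (8R,9R)-9-bromo-8-hydroxy-8,9-dihydro derivative of 25 (daucane numbering; bromine β, hydroxyl α) | CC(C)[C@]1(O)CC[C@]2(C)C[C@@H](Br)[C@](C)(O)C[C@@H](OC(=O)c3ccc(O[Si](C)(C)C(C)(C)C)cc3)[C@H]21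
A1 | alternative 1 | racemic 2-bromo-3,6-dimethylcyclohepta-2,5-dien-1-ol | CC1=C(Br)C(O)CC(C)=CC1
A2 | alternative 2 | (3R)-7-[1-(tert-butyldimethylsilyloxy)-2-methylcyclopropyl]-6-methyl-3-(propan-2-yl)-3-(triethylsilyloxy)hept-6-en-1-yne | C#C[C@](O[Si](CC)(CC)CC)(C(C)C)CCC(C)=CC1(O[Si](C)(C)C(C)(C)C)CC1C
A3 | alternative 2 | bicyclic diene enol ether (C4 triethylsilyl ether, C9 tert-butyldimethylsilyl enol ether, C5=C6 alkene) | CC(C)[C@]1(O[Si](CC)(CC)CC)CC[C@]2(C)C=C(O[Si](C)(C)C(C)(C)C)C(C)CC=C12
A4 | alternative 3 | cyclopentane with the C4 triethylsilyloxy/isopropyl carbon, the C5 1-(tert-butyldimethylsilyloxy)vinyl group and the C1 methyl/3-(trimethylsilyl)but-2-enyl carbon | CC(C)[C@]1(O[Si](CC)(CC)CC)CC[C@](C)(CC=C(C)[Si](C)(C)C)[C@H]1C(=C)O[Si](C)(C)C(C)(C)C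
A5 | alternative 3 | bicyclic C6 ketone (C4 triethylsilyl ether, C8=C9 alkene, trans-fused) | CC(C)[C@]1(O[Si](CC)(CC)CC)CC[C@]2(C)CC=C(C)CC(=O)[C@H]21
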